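**Assumption on the chemistry:** triester 3 is expected as an E/Z mixture and is drawn as Z, the isomer that lactonizes; the two interconvert through the dienol in step 2, so the geometry from step 1 does not matter.

## Analysis of the target

Target 18 is a depside: two benzene rings joined by an aryl ester whose carbonyl carbon sits on ring A and whose oxygen is O-4 of ring B. It has no stereocenter, so every problem is one of regiochemistry and chemoselectivity. Ring B (C1 CO2H, C2 OH, C3 CH3, C4 O-acyl, C5 H, C6 CH3) is 3-methylorsellinic acid, which can be bought as its methyl ester 12. Ring A carries five contiguous substituents (C1 acyl, C2 OCH3, C3 CH2OH, C4 OCH3, C5 H, C6 CH3), with the hydroxymethyl carbon locked between two methoxy groups. The sensitive groups are the C3 benzylic alcohol (it ionizes in acid because both ortho methoxy groups stabilize the cation, and it can be hydrogenolyzed), the inter-ring ester (cleaved by hydroxide or alkoxide), the salicylic acid of ring B (decarboxylates in hot acid) and the free phenol. Three things make the synthesis hard: electrophiles attack an orsellinate dimethyl ether at C5 and not at C3; the ring A carboxyl is flanked by OCH3 and CH3 and is slow in acyl substitution; ring B offers two hydroxyl groups. The plan rests on reading C3–C4 of ring A (the CH2O-bearing and the CH3O-bearing carbons) as the two carbons of ynol ether 8, and C5, C6, C1, C2 (H, CH3, ester, OCH3) as C3, C4, C5, C6 of 2-pyrone 4. Ring A then comes from one cycloaddition with every substituent and both methyl ethers already in place.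

## Retrosynthetic reasoning

**18 back to 17 and 16.** Only protecting groups are removed at the end. The Si–O bond of 17 is cut last under buffered, near-neutral conditions, so that the acid-labile C3 benzylic alcohol is exposed once and never meets strong acid or base. The benzyl ester of 16 is cut one step earlier by hydrogenolysis, while the bulky silyl ether still shields the benzylic C–O bond from reduction.

**16 back to 11 and 14.** The inter-ring acyl–oxygen bond is cut because it is the only bond joining two independently accessible halves. The forward reaction must acylate O-4 of 14 and leave the chelated, doubly flanked O-2 alone. It must also avoid acid: the classical depside coupling works in a strongly acidic anhydride medium that would ionize the C3 benzylic C–O bond of 11. The acid is therefore activated as acyl chloride 15 under neutral conditions and coupled with base.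

**14 back to 13 and 12.** Ring B is bought as 12. The methyl ester is exchanged for a benzyl ester by way of acid 13, because a benzyl ester can be removed at the end without touching the inter-ring ester.

**11 back to 10.** The O–CH3 bond of the ester is cut, not the acyl–oxygen bond. The carbonyl of 10 is shielded by the ortho OCH3 and CH3 groups, whereas the methyl carbon is open to a soft nucleophile.

**10 back to 4 and 8 through 9.** The ring A bonds C2–C3 and C4–C5 are cut. This returns the pentasubstituted arene to a pyrone that holds H, CH3, ester and OCH3 on four adjacent carbons and to an alkyne that holds the remaining OCH3 and the oxymethyl group. No aromatic substitution is needed, so the C3 versus C5 problem does not arise. The forward reaction must join the carbon of 8 that carries the CH2OSi group to C6 of 4 and the methoxy-bearing carbon to C3 of 4; bridged lactone 9 must then lose its lactone bridge to aromatize.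

**4 back to 3, 1 and 2.** The lactone C–O bond of 4 is opened to triester 3, and 3 is cut at the bond between the malonate carbon and the methyl-bearing alkene carbon. Both forward steps are classical: conjugate addition of 1 to 2, then thermal ring closure with loss of one equivalent of alcohol. Using methyl esters throughout removes any risk of ester scrambling.

**8 back to 7, 6 and 5.** The silyl ether is cut to alcohol 7. Its C–C bond to the hydroxymethyl carbon is cut to acetylide 6 and a one-carbon aldehyde electrophile, and 6 comes from acetal 5 by double elimination.

## Alternatives that were turned down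

**Alternative 1: ring B by biomimetic aromatization.**
- Disconnection: the C1–C6 bond of ring B, opening the arene to the acyclic diketo-dioxinone A1.
- Forward key step: a tertiary amine base triggers an intramolecular aldol reaction of A1. The dioxinone C5 adds to the terminal methyl ketone and water is lost, giving benzodioxinone A2.
- For: the conditions are mild, the regiochemistry is fixed by the chain, and the precedent is strong. In A2 the carboxyl and the 2-OH are tied up together, so the 4-OH is the only free hydroxyl. On that point A2 is a better coupling partner than 14, and its key step is more certain than step 5.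
- Against: it spends the ring-forming step on the half that can be bought as 12. A1 needs several C–C bond-forming steps. The acetonide must later be opened by an oxygen nucleophile, which threatens the inter-ring ester; if it is opened before coupling, the advantage over 14 is lost. Ring A, the harder half, is untouched.
- Comparison: the chosen route reaches the ring B partner in two steps from 12 and puts the ring construction where the substitution pattern is the problem.

**Alternative 2: ring A grown on a ring B butynoate.**
- Disconnection: the ring A bonds C1–C2 and C5–C6, with the inter-ring ester already in place.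
- Forward key step: normal-demand Diels–Alder reaction of aryl but-2-ynoate A3 with the dioxygenated silyl ketene acetal diene A4. Loss of an alcohol and of the silyl group aromatizes the adduct to A5.
- For: the inter-ring ester is made by acylating the phenol with an unhindered alkynoic acid, so the hindered esterification of step 9 disappears. On that point, and in convergence, this alternative is stronger.
- Against: the cycloaddition delivers C2 as a free, chelated phenol. It must then be methylated between the ester and the oxymethyl group in the presence of the base-labile aryl ester. Diene A4 is tetrasubstituted, carries the oxymethyl group on its central carbon and is hydrolytically fragile, and it must react with a beta-methyl ynoate, which is a sluggish dienophile. The benzyl ether on the dimethoxybenzylic carbon of A5 has to be hydrogenolyzed on the correct side of oxygen; cleavage on the ring side would give a C3 methyl group.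
- Comparison: in the chosen strategy both methyl ethers arrive at the correct oxidation level, and ring A is made and checked as a small molecule before the coupling. The price is the hindered esterification.

**Alternative 3: aryne installs CH3 and CO2H together.**
- Disconnection: the C6–CH3 and C1–CO2H bonds of ring A, starting from the symmetric aryl bromide A6.
- Forward key step: a hindered lithium amide removes the proton between bromine and methoxy, and loss of bromide gives the aryne. A methyl Grignard reagent adds at the carbon remote from the methoxy group, and the aryl anion next to the methoxy group is carboxylated to acid A7.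
- For: it is the shortest way to a ring A acid. The direction of addition to a 3-alkoxyaryne is well understood, and the free acid is obtained directly, so no ester cleavage like step 6 is needed. In step economy it is stronger than the chosen route.
- Against: three components must react in order in one flask. The amide base and the amine it releases compete with the methyl nucleophile for the aryne. Any protonation of the aryl anion gives an arene without the carboxyl group. The carboxylation takes place at a carbon flanked by OCH3 and the new CH3.
- Comparison: the chosen route is longer, but ring A comes from a thermal step without added reagents, its only by-product is a gas, and its regiochemistry is set by the polarity of the two partners.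

Key step: step 5

## Route

Step 1
Reactants: 1 dimethyl malonate; 2 methyl but-2-ynoate
Product: 3 trimethyl (Z)-2-methylprop-1-ene-1,3,3-tricarboxylate
Conditions: NaOMe (1.05 equiv), MeOH, 0 → 65 °C; then AcOH (1.05 equiv)
Reagents that add atoms: none
Why: Michael addition of sodium dimethyl malonate to the ynoate; the adduct is a stabilized glutaconate anion, which drives the addition, and any methoxide that adds to 2 first gives a beta-methoxycrotonate that reaches 3 by addition–elimination, while the all-methyl ester set excludes scrambling by transesterification.

Step 2
Reactants: 3 trimethyl (Z)-2-methylprop-1-ene-1,3,3-tricarboxylate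
Product: 4 methyl 6-methoxy-4-methyl-2-oxo-2H-pyran-5-carboxylate
Conditions: Ph2O, 190–200 °C, MeOH distilled off
Reagents that add atoms: none
Why: Thermal lactonization in which the enol oxygen of the malonate unit attacks the conjugated ester (6-exo-trig acyl substitution) and methanol leaves the mixture; this is the known ring closure of alkoxycarbonyl-glutaconates to 6-alkoxy-2-pyrone-5-carboxylates, and the E isomer feeds in through the dienol.

Step 3
Reactants: 5 2-chloro-1,1-dimethoxyethane (chloroacetaldehyde dimethyl acetal)
Product: 7 3-methoxyprop-2-yn-1-ol, via lithium methoxyacetylide 6 (not isolated)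
Conditions: Et2NH, n-BuLi (3.1 equiv each), THF, 0 °C; then (CH2O)n, −78 → 20 °C; H2O quench
Reagents that add atoms: paraformaldehyde as formaldehyde, C=O
Why: LiNEt2 effects two eliminations (MeOH, then HCl) and deprotonates the methoxyacetylene formed, the established route from chloroacetaldehyde acetals to metal alkoxyacetylides, and the acetylide adds to formaldehyde; a basic aqueous quench keeps the ynol ether away from acid.

Step 4
Reactants: 7 3-methoxyprop-2-yn-1-ol
Product: 8 tert-butyl(3-methoxyprop-2-ynyloxy)dimethylsilane
Conditions: TBSCl, imidazole, DMF, 0 °C
Reagents that add atoms: tert-butyldimethylsilyl chloride, CC(C)(C)[Si](C)(C)Cl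
Why: Standard silylation of a primary alcohol under basic conditions; capping the hydroxyl also removes the group that would start a Meyer–Schuster rearrangement of the alkoxypropargyl alcohol.

Step 5
Reactants: 4 methyl 6-methoxy-4-methyl-2-oxo-2H-pyran-5-carboxylate; 8 tert-butyl(3-methoxyprop-2-ynyloxy)dimethylsilane
Product: 10 methyl 3-(tert-butyldimethylsilyloxymethyl)-2,4-dimethoxy-6-methylbenzoate, via bridged lactone cycloadduct 9 (not isolated)
Conditions: 8 (2 equiv), PhMe, 120 °C, sealed tube
Reagents that add atoms: none
Why: Inverse-electron-demand Diels–Alder reaction followed by retro-Diels–Alder loss of CO2; the closest known cases are the cycloadditions of ester-bearing 2-pyrones with ynamines, ketene acetals and alkoxyalkynes. The diene is C3–C6 of 4, whose LUMO is lowered by the lactone carbonyl and the C5 ester, and the dienophile is the electron-rich triple bond of 8. Bonding should be asynchronous: the alkyne carbon beta to oxygen, which carries the CH2OSi group and the larger HOMO coefficient, bonds to pyrone C6 (beta to the C5 ester and delta to the lactone carbonyl), and the methoxy-bearing carbon closes onto C3. Ring A is thus closed as a six-membered carbocycle by an intermolecular (4+2) cycloaddition that forms its C2–C3 and C4–C5 bonds and gives the 2-oxabicyclo[2.2.2]octadienone 9. Lactone 9 should lose CO2 by cycloreversion at the reaction temperature, and aromatization makes the sequence irreversible. No stereocenter remains, because the two bridgehead centers of 9 form as a racemate and are erased when CO2 leaves. The only selectivity needed is regiochemical and it is secured by this polarity match, since the reverse orientation would join the nucleophilic alkyne carbon to C3, alpha to the lactone carbonyl. A methyl ynol ether has no beta-hydrogen on its O-alkyl group, so the retro-ene path to a ketene that limits ethoxy- and tert-butoxyalkynes is closed and 8 should tolerate the heating.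

Step 6
Reactants: 10 methyl 3-(tert-butyldimethylsilyloxymethyl)-2,4-dimethoxy-6-methylbenzoate
Product: 11 3-(tert-butyldimethylsilyloxymethyl)-2,4-dimethoxy-6-methylbenzoic acid
Conditions: n-PrSLi (3 equiv, preformed), HMPA, 20 °C; then cold dilute HCl to pH 4
Reagents that add atoms: none
Why: SN2 dealkylation at the ester methyl carbon by a soft thiolate, chosen because the carbonyl is shielded by the ortho OCH3 and CH3 groups; aryl methyl ethers need far higher temperatures and the silyl ether is inert to thiolate.

Step 7
Reactants: 12 methyl 2,4-dihydroxy-3,6-dimethylbenzoate
Product: 13 2,4-dihydroxy-3,6-dimethylbenzoic acid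
Conditions: KOH (aq.), MeOH, 80 °C, argon; then HCl to pH 2 at 0 °C
Reagents that add atoms: potassium hydroxide, [K+].[OH-]
Why: Saponification; the hindered, electron-rich ester needs hot concentrated alkali, the carboxylate salt is stable to decarboxylation, and cold acidification liberates the acid without heating it in acid.

Step 8
Reactants: 13 2,4-dihydroxy-3,6-dimethylbenzoic acid
Product: 14 benzyl 2,4-dihydroxy-3,6-dimethylbenzoate
Conditions: BnBr (1.05 equiv), KHCO3, DMF, 25 °C
Reagents that add atoms: benzyl bromide, BrCc1ccccc1
Why: Carboxylate alkylation (SN2); KHCO3 ionizes only the carboxylic acid, so the phenols, and in particular the chelated 2-OH, are not benzylated.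

Step 9
Reactants: 11 3-(tert-butyldimethylsilyloxymethyl)-2,4-dimethoxy-6-methylbenzoic acid; 14 benzyl 2,4-dihydroxy-3,6-dimethylbenzoate
Product: 16 benzyl 4-[3-(tert-butyldimethylsilyloxymethyl)-2,4-dimethoxy-6-methylbenzoyl]oxy-2-hydroxy-3,6-dimethylbenzoate, via acyl chloride 15 (not isolated)
Conditions: 1-chloro-N,N,2-trimethylprop-1-en-1-amine (1.05 equiv), CH2Cl2, 0 → 20 °C; then 14, Et3N, DMAP (cat.), 0 → 20 °C
Reagents that add atoms: none
Why: The alpha-chloroenamine turns the acid into acyl chloride 15 without releasing acid, so the benzylic silyl ether survives, and DMAP-catalyzed acylation then takes place at the free 4-OH because the 2-OH is hydrogen-bonded to the ester carbonyl and flanked on both sides; doubly ortho-substituted aroyl chlorides are known to acylate phenols under such conditions.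

Step 10
Reactants: 16 benzyl 4-[3-(tert-butyldimethylsilyloxymethyl)-2,4-dimethoxy-6-methylbenzoyl]oxy-2-hydroxy-3,6-dimethylbenzoate
Product: 17 4-[3-(tert-butyldimethylsilyloxymethyl)-2,4-dimethoxy-6-methylbenzoyl]oxy-2-hydroxy-3,6-dimethylbenzoic acid
Conditions: H2 (1 atm), Pd/C, EtOAc, 20 °C
Reagents that add atoms: none
Why: Hydrogenolysis of a benzyl ester over Pd/C in a neutral solvent; the aryl ester, the aryl ethers and the silyl ether are inert, and the bulky silyl group together with the absence of strong acid should protect the ring A benzylic C–O bond.

Step 11
Reactants: 17 4-[3-(tert-butyldimethylsilyloxymethyl)-2,4-dimethoxy-6-methylbenzoyl]oxy-2-hydroxy-3,6-dimethylbenzoic acid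
Product: 18 4-[3-(hydroxymethyl)-2,4-dimethoxy-6-methylbenzoyl]oxy-2-hydroxy-3,6-dimethylbenzoic acid
Conditions: Bu4NF (3 equiv), AcOH (3 equiv), THF, 0 → 20 °C; pH 4–5 phosphate buffer work-up
Reagents that add atoms: none
Why: Fluoride-induced Si–O cleavage driven by Si–F bond formation; buffering with AcOH keeps both free alkoxide (which would threaten the inter-ring ester) and strong acid (which would ionize the benzylic alcohol) out of the mixture.

## Compound list

1 | dimethyl malonate | COC(=O)CC(=O)OC | starting material
2 | methyl but-2-ynoate | CC#CC(=O)OC | starting material
3 | trimethyl (Z)-2-methylprop-1-ene-1,3,3-tricarboxylate | COC(=O)C(C(=O)OC)/C(C)=C\C(=O)OC | intermediate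
4 | methyl 6-methoxy-4-methyl-2-oxo-2H-pyran-5-carboxylate | COC(=O)C1=C(OC)OC(=O)C=C1C | intermediate
5 | 2-chloro-1,1-dimethoxyethane | COC(CCl)OC | starting material
6 | lithium methoxyacetylide | [Li]C#COC | intermediate (not isolated)
7 | 3-methoxyprop-2-yn-1-ol | COC#CCO | intermediate
8 | tert-butyl(3-methoxyprop-2-ynyloxy)dimethylsilane | COC#CCO[Si](C)(C)C(C)(C)C | intermediate
9 | methyl 7-(tert-butyldimethylsilyloxymethyl)-1,8-dimethoxy-5-methyl-3-oxo-2-oxabicyclo[2.2.2]octa-5,7-diene-6-carboxylate (racemic) | O=C1OC2(OC)C(CO[Si](C)(C)C(C)(C)C)=C(OC)C1C(C)=C2C(=O)OC | intermediate (not isolated)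
10 | methyl 3-(tert-butyldimethylsilyloxymethyl)-2,4-dimethoxy-6-methylbenzoate | COC(=O)c1c(C)cc(OC)c(CO[Si](C)(C)C(C)(C)C)c1OC | intermediate
11 | 3-(tert-butyldimethylsilyloxymethyl)-2,4-dimethoxy-6-methylbenzoic acid | COc1cc(C)c(C(=O)O)c(OC)c1CO[Si](C)(C)C(C)(C)C | intermediate
12 | methyl 2,4-dihydroxy-3,6-dimethylbenzoate | COC(=O)c1c(C)cc(O)c(C)c1O | starting material
13 | 2,4-dihydroxy-3,6-dimethylbenzoic acid | Cc1cc(O)c(C)c(O)c1C(=O)O | intermediate
14 | benzyl 2,4-dihydroxy-3,6-dimethylbenzoate | Cc1cc(O)c(C)c(O)c1C(=O)OCc1ccccc1 | intermediate
15 | 3-(tert-butyldimethylsilyloxymethyl)-2,4-dimethoxy-6-methylbenzoyl chloride | COc1cc(C)c(C(=O)Cl)c(OC)c1CO[Si](C)(C)C(C)(C)C | intermediate (not isolated)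
16 | benzyl 4-[3-(tert-butyldimethylsilyloxymethyl)-2,4-dimethoxy-6-methylbenzoyl]oxy-2-hydroxy-3,6-dimethylbenzoate | COc1cc(C)c(C(=O)Oc2cc(C)c(C(=O)OCc3ccccc3)c(O)c2C)c(OC)c1CO[Si](C)(C)C(C)(C)C | intermediate
17 | 4-[3-(tert-butyldimethylsilyloxymethyl)-2,4-dimethoxy-6-methylbenzoyl]oxy-2-hydroxy-3,6-dimethylbenzoic acid | COc1cc(C)c(C(=O)Oc2cc(C)c(C(=O)O)c(O)c2C)c(OC)c1CO[Si](C)(C)C(C)(C)C | intermediate
18 | 4-[3-(hydroxymethyl)-2,4-dimethoxy-6-methylbenzoyl]oxy-2-hydroxy-3,6-dimethylbenzoic acid | COc1cc(C)c(C(=O)Oc2cc(C)c(C(=O)O)c(O)c2C)c(OC)c1CO | target

## Step count and least certain steps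

Total step count: 11. Longest linear sequence: 7 steps (steps 1, 2, 5, 6, 9, 10, 11; the branch through steps 3, 4, 5, 6, 9, 10, 11 is equally long).

**Step 5 (key step).** The 6-methoxy group donates into the diene and raises its LUMO. The cycloaddition may therefore be slow enough for thermal or hydrolytic loss of the ynol ether to win. A stepwise addition could also be followed by ring opening at the acetal-like C6 instead of closure onto C3. Fallback: abandon the cycloaddition and derive ring A from the purchased skeleton of 12 by side-chain oxidation. From 12, exhaustive O-methylation (Me2SO4, K2CO3, acetone, reflux) should give methyl 2,4-dimethoxy-3,6-dimethylbenzoate F1. Radical bromination (N-bromosuccinimide, light, PhCF3) is expected at the C3 methyl group, whose benzylic radical lies between two methoxy groups, and should give methyl 3-(bromomethyl)-2,4-dimethoxy-6-methylbenzoate F2. Solvolysis (CaCO3, aqueous dioxane) gives methyl 3-(hydroxymethyl)-2,4-dimethoxy-6-methylbenzoate F3. Silylation as in step 4 rejoins the route at 10.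

**Step 2.** Lactonization may be incomplete, or the triester may decompose at the temperature needed. Closure in the other sense, through the enol of the unsaturated ester onto a malonate carbonyl, would place the ester at pyrone C3. By the same polarity rule such an isomer would still map onto arene 10, because ring A has a methoxy group on each side of C3. Fallback: replace thermal loss of alcohol by acyl activation of a free acid. From 1, addition of its sodium salt (NaH, THF) to tert-butyl but-2-ynoate should give 1-tert-butyl 3,3-dimethyl (Z)-2-methylprop-1-ene-1,3,3-tricarboxylate F4. CF3CO2H removes the tert-butyl group to give (Z)-5-methoxy-4-(methoxycarbonyl)-3-methyl-5-oxopent-2-enoic acid F5. Oxalyl chloride followed by Et3N closes the malonate enol oxygen onto the acid chloride at low temperature and rejoins the route at 4.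

**Step 3.** The alkoxypropargyl alcohol may be lost during isolation, by acid-catalyzed Meyer–Schuster rearrangement or hydration of the ynol ether, or by evaporation of this small, water-soluble product. Fallback: never liberate the alcohol. From acetylide 6, after addition to formaldehyde, the lithium 3-methoxyprop-2-yn-1-olate F6 is silylated in the same flask with excess TBSCl, enough to consume the LiOMe that is also present. This gives 8 directly, and the route is rejoined at 8.

**Step 9.** Acyl transfer at the doubly ortho-substituted carbonyl may be slow. That would leave time for acylation of the chelated 2-OH or for double acylation. Fallback: block the 2-OH so that only one hydroxyl can react and a full phenoxide can be used.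
- From 14, selective 4-O-allylation (allyl bromide, K2CO3, acetone) gives benzyl 4-(allyloxy)-2-hydroxy-3,6-dimethylbenzoate F7.
- Benzylation of the 2-OH (BnBr, K2CO3, DMF, 60 °C) gives benzyl 4-(allyloxy)-2-(benzyloxy)-3,6-dimethylbenzoate F8.
- Deallylation (Pd(PPh3)4, morpholine, THF) gives benzyl 2-(benzyloxy)-4-hydroxy-3,6-dimethylbenzoate F9.
- The sodium salt of F9 (NaH, THF) with acyl chloride 15 gives benzyl 2-(benzyloxy)-4-[3-(tert-butyldimethylsilyloxymethyl)-2,4-dimethoxy-6-methylbenzoyl]oxy-3,6-dimethylbenzoate F10.
- Hydrogenolysis under the conditions of step 10 removes both benzyl groups and rejoins the route at 17.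

**Step 11.** The liberated benzylic alcohol may ionize in the presence of the free carboxylic acid of the same molecule during reaction or work-up. That would lead to ether formation or alkylation of the electron-rich ring B. Basic fluoride could also cleave the inter-ring ester. Fallback: reverse the order of the two deprotections, so that the silyl ether is removed while the acid is still masked and the final step is neutral, needing only filtration. From 16, Bu4NF and AcOH give benzyl 2-hydroxy-4-[3-(hydroxymethyl)-2,4-dimethoxy-6-methylbenzoyl]oxy-3,6-dimethylbenzoate F11. A short hydrogenolysis (H2, Pd/C, EtOAc) then gives 18 directly.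

## Further compounds

F1 | step 5 | methyl 2,4-dimethoxy-3,6-dimethylbenzoate | COC(=O)c1c(C)cc(OC)c(C)c1OC
F2 | step 5 | methyl 3-(bromomethyl)-2,4-dimethoxy-6-methylbenzoate | COC(=O)c1c(C)cc(OC)c(CBr)c1OC
F3 | step 5 | methyl 3-(hydroxymethyl)-2,4-dimethoxy-6-methylbenzoate | COC(=O)c1c(C)cc(OC)c(CO)c1OC
F4 | step 2 | 1-tert-butyl 3,3-dimethyl (Z)-2-methylprop-1-ene-1,3,3-tricarboxylate | COC(=O)C(C(=O)OC)/C(C)=C\C(=O)OC(C)(C)C
F5 | step 2 | (Z)-5-methoxy-4-(methoxycarbonyl)-3-methyl-5-oxopent-2-enoic acid | COC(=O)C(C(=O)OC)/C(C)=C\C(=O)O
F6 | step 3 | lithium 3-methoxyprop-2-yn-1-olate | [Li+].COC#CC[O-]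
F7 | step 9 | benzyl 4-(allyloxy)-2-hydroxy-3,6-dimethylbenzoate | C=CCOc1cc(C)c(C(=O)OCc2ccccc2)c(O)c1C
F8 | step 9 | benzyl 4-(allyloxy)-2-(benzyloxy)-3,6-dimethylbenzoate | C=CCOc1cc(C)c(C(=O)OCc2ccccc2)c(OCc2ccccc2)c1C
F9 | step 9 | benzyl 2-(benzyloxy)-4-hydroxy-3,6-dimethylbenzoate | Cc1cc(O)c(C)c(OCc2ccccc2)c1C(=O)OCc1ccccc1
F10 | step 9 | benzyl 2-(benzyloxy)-4-[3-(tert-butyldimethylsilyloxymethyl)-2,4-dimethoxy-6-methylbenzoyl]oxy-3,6-dimethylbenzoate | COc1cc(C)c(C(=O)Oc2cc(C)c(C(=O)OCc3ccccc3)c(OCc3ccccc3)c2C)c(OC)c1CO[Si](C)(C)C(C)(C)C
F11 | step 11 | benzyl 2-hydroxy-4-[3-(hydroxymethyl)-2,4-dimethoxy-6-methylbenzoyl]oxy-3,6-dimethylbenzoate | COc1cc(C)c(C(=O)Oc2cc(C)c(C(=O)OCc3ccccc3)c(O)c2C)c(OC)c1CO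
A1 | alternative 1 | 6-(3,5-dioxohexan-2-yl)-2,2-dimethyl-4H-1,3-dioxin-4-one | CC(=O)CC(=O)C(C)C1=CC(=O)OC(C)(C)O1
A2 | alternative 1 | 7-hydroxy-2,2,5,8-tetramethyl-4H-benzo[d][1,3]dioxin-4-one | Cc1cc(O)c(C)c2OC(C)(C)OC(=O)c12
A3 | alternative 2 | benzyl 2-(benzyloxy)-4-(but-2-ynoyloxy)-3,6-dimethylbenzoate | CC#CC(=O)Oc1cc(C)c(C(=O)OCc2ccccc2)c(OCc2ccccc2)c1C
A4 | alternative 2 | [2-(benzyloxymethyl)-1,3-dimethoxybuta-1,3-dienyloxy]trimethylsilane | COC(O[Si](C)(C)C)=C(COCc1ccccc1)C(OC)=C
A5 | alternative 2 | benzyl 2-(benzyloxy)-4-[3-(benzyloxymethyl)-2-hydroxy-4-methoxy-6-methylbenzoyl]oxy-3,6-dimethylbenzoate | COc1cc(C)c(C(=O)Oc2cc(C)c(C(=O)OCc3ccccc3)c(OCc3ccccc3)c2C)c(O)c1COCc1ccccc1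
A6 | alternative 3 | (4-bromo-2,6-dimethoxybenzyloxy)triisopropylsilane | COc1cc(Br)cc(OC)c1CO[Si](C(C)C)(C(C)C)C(C)C
A7 | alternative 3 | 2,4-dimethoxy-6-methyl-3-(triisopropylsilyloxymethyl)benzoic acid | COc1cc(C)c(C(=O)O)c(OC)c1CO[Si](C(C)C)(C(C)C)C(C)C
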